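**Steady loss.** If the loss of starting material per enzyme holds steady, one number reckoned from the earlier runs serves both new flasks, summer and midnight.

common to all: starting material 0.10 M; free enzyme 12 µM

| run | second substrate | scavenger | remark | time |
|---|---|---|---|---|
| grey | 0.25 M | 0.033 M | run made earlier |  |
| blue | 0.25 M | 0.037 M | run made earlier |  |
| violet | 0.25 M | 0.051 M | run made earlier |  |
| summer | 0.250 M | 0.0300 M |  | 8.0 min |
| midnight | 0.250 M | 0.0450 M |  | 8.0 min |

| run | time / min | starting material / % | target / % |
|---|---|---|---|
| grey | 0.333 | 99.2 | 0.8 |
| grey | 0.667 | 98.6 | 1.0 |
| grey | 1.00 | 98.3 | 0.8 |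
| grey | 2.00 | 96.9 | 2.3 |
| grey | 4.00 | 93.6 | 4.8 |
| blue | 0.333 | 98.9 | 0.9 |
| blue | 0.667 | 98.2 | 0.4 |
| blue | 1.00 | 97.9 | 1.1 |
| blue | 2.00 | 96.6 | 3.0 |
| blue | 4.00 | 93.8 | 4.7 |
| violet | 0.333 | 98.9 | 0.3 |
| violet | 1.00 | 97.7 | 1.1 |
| violet | 2.00 | 96.6 | 1.9 |
| violet | 3.00 | 94.8 | 3.5 |
| violet | 4.00 | 92.8 | 4.1 |

(each reading ± 0.5 percentage points)

- amounts and yields of first product count idle adduct too
- the numbers in the tables scatter by 0.5 percentage points (one standard deviation)
- reactions considered so far: starting material + free enzyme <-> first complex; first complex -> loaded enzyme + first product; second substrate + loaded enzyme <-> second complex; second complex -> free enzyme + target; starting material + first product <-> idle adduct; scavenger + first product -> scavenged by-product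
- what has gone from starting material into another species counts as reacted, even if it can come back

- part of the starting material that has reacted at the end, summer
- part of the starting material that has reacted at the end, midnight
- what raising the concentration of scavenger from its lowest to its highest value here does to the part of the starting material that has reacted (changes below 5 percentage points count as none) (it falls / no change / it rises)

**First link.** Average the grey, blue and violet readings. At 4.00 min you find 6.60 % of the starting material gone, and at 2.00 min 3.30 %. The loss has reached twice its earlier value in twice the time, so the rate has not drifted within the scatter.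

**Second link.** Dividing by enzyme and time gives 138 min⁻¹ of starting material consumed per enzyme charged, with starting material held in idle adduct counted in, an apparent turnover frequency.

**Third link.** Between blue and violet the loss differs by 1 percentage point, less than the 5 points that counts, so you carry one value to both flasks. Over 8.0 min with 12 µM of free enzyme it gives 13.2 % reacted. That reckons to about 0.0132 M of first product, less than summer's 0.0300 M of scavenger.

**Weak link.** Doubling assumes that the loss beyond target, read as idle adduct, keeps growing. Were it to stop at 2.1 points, you would get 11.1 %. But the readings put it at 0.9 points at 2.00 min, so as read it was still rising, and you keep 13.2 %.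

**The forecast.** It stands lower, at 12.2 % for summer and 12 % for midnight, with the trend no change, on “no clear scavenger effect within the scatter”.

**The result.** Summer gives 12.8 % and midnight 12.6 %, and the trend is no change, with a change of −0.23 points.

    starting material + free enzyme ⇌ first complex (K = 13.0 M⁻¹, k = 4.50 × 10⁵ M⁻¹ min⁻¹)
    first complex → loaded enzyme + first product (k = 2000 min⁻¹)
    second substrate + loaded enzyme ⇌ second complex (K = 1.60 M⁻¹, k = 43000 M⁻¹ min⁻¹)
    second complex → free enzyme + target (k = 380 min⁻¹)
    starting material + first product ⇌ idle adduct, settled at all times (K = 9.10 M⁻¹)
    scavenger + first product → scavenged by-product (k = 2.20 M⁻¹ min⁻¹)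

**Not at rest.** For a neighbour like midnight with 3.0 × 10⁻⁵ M of free enzyme, the apparent turnover frequency reckons 33.0 %, and that flask gives 29.8 %. At 8.0 min summer and midnight still hold 87 % and 87 % of their starting material, and neither has come to rest. Carried to 80.0 min, the same steady reckoning gives 132 %, more than was charged. By then summer has reached 85.1 % and midnight 84.1 %, and summer's free scavenger is down to 3.09 % of its charge.

All runs were computed on assumed constants; the scatter is artificial.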